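Remark on the chemistry: compounds 3, 9, 15 and 19 are assumed to be catalogue chemicals. Rings are lettered A to G in the order of the SMILES string; position 1 of rings B to G carries the ether oxygen on the side of ring A, except that D1 carries the oxygen to ring C and D6 that to ring E. "AB-aryloxy" stands for 2,6-dimethoxy-4-(2,4,6-trimethoxyphenoxy)phenoxy and "DEFG-aryloxy" for 3,4,5-trimethoxy-2-{3,5-dimethoxy-4-[3,5-dimethoxy-4-(3,4,5-trimethoxyphenoxy)phenoxy]phenoxy}phenoxy.

## The problem

Compound 28 is a phlorotannin heptamer: seven benzene rings held together only by six diaryl ether oxygens, carrying seventeen free phenolic hydroxyls, with no carbon–carbon bond between rings. There is no stereocentre, so nothing has to be set or relayed; the task is one of oxygenation pattern and of crowded aryl–oxygen bonds. Each ether oxygen joins a ring carbon flanked by two oxygenated carbons (A1, B4, C4, D6, E4, F4) to a carbon with a free ortho position (B1, C1, D1, E1, F1, G1), so every coupling involves a 2,6-dioxygenated phenol or its equivalent. Ring D is the only unsymmetrical ring: it is pentaoxygenated, its two aryloxy groups (D1, D6) are adjacent, and its two neighbouring oxygens must be told apart. The free polyphenol is oxidised easily, above all in base, so the hydroxyls must stay masked until the last step and the unmasking must spare the diaryl ethers. The feature that opens the key step is ring C: its ether carbon C4 lies between the hydroxylated C3 and C5, its ether carbon C1 lies opposite, and C2 and C6 carry hydrogen. C3–C4–C5 is therefore an aryloxymalonyl unit and C2–C1–C6 a 3-aryloxyglutaconate whose two ester groups can later leave as carbon dioxide; the ring is symmetrical about the C1–C4 axis, so the union raises no regiochemical question.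

## Retrosynthesis

**28 from 27.** The fifteen O–methyl bonds are cut last. Methyl ethers are chosen because every arene building block is available in methylated form and because they survive copper coupling, peracid, base and acid chloride chemistry. Benzyl ethers would give a milder end but would multiply the building-block work. The forward reaction must cleave fifteen alkyl aryl ethers and leave six diaryl ethers untouched.

**27 from 25.** The two C–CO2Me bonds at C2 and C6 are cut, by way of diacid 26. The esters are needed only to make the glutaconate carbons nucleophilic. In 26 each carboxyl is ortho and para to hydroxyl, which is the arrangement that loses carbon dioxide readily in the classical phloroglucinol synthesis. The forward reaction is saponification of two hindered salicylate-type esters and protodecarboxylation.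

**25 from 8 and 22 (key disconnection).** The ring bonds C2–C3 and C5–C6 are cut. The neighbouring cut, an ether disconnection at C4–O or C1–O, would ask for a copper coupling between two large, crowded, electron-rich fragments at the end of the synthesis. The ring synthesis instead attaches both ether oxygens beforehand to small reactive partners without any metal. The heptamer falls into a dimer (8) and a tetramer (22), and ring C with its four oxygens is no longer a building block. The forward reaction must acylate both terminal carbons of the glutaconate, close the ring at carbon and not at oxygen, and aromatise.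

**22 from 18 and 19.** The two C–Cl bonds lead back to diacid 21, the esters to malonate 20, and the O–C(malonyl) bond to phenol 18 and chloromalonate 19. The D1 oxygen is the least hindered oxygen of ring D, and alkylation of ortho-alkoxyphenols by 19 is an established reaction. The forward sequence asks only that 21 and 22 be handled cold.

**18 from 14 and 15.** The D1 hydroxyl is traced to a formyl group (16), and the D6–O bond is then cut to phenol 14 and bromoaldehyde 15. The formyl group of 15 does three things: it is the latent D1 oxygen, it activates the adjacent C–Br bond for etherification, and it tells the two catechol oxygens of ring D apart without a protecting group. Selective arylation of a trimethoxycatechol would offer no such control.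

**14 from 10 and 11.** The E1 hydroxyl is again traced to a formyl group (12), and the E4–O–F1 bond is cut to bromide 10 and syringaldehyde 11. Compound 11 supplies ring E as a hindered phenol whose para formyl group is the masked E1 oxygen. The forward steps are an Ullmann etherification and a Baeyer–Villiger oxidation.

**10 from 1 and 9.** The F4–O–G1 bond is cut. Iodide 9 is chosen so that the coupling takes place at C–I and the bromine of 1 is kept as the handle for the next etherification. Both partners are catalogue compounds.

**8 from 5 and 7; 7 from 6.** The O–C3 bond of the glutaconate is cut to phenol 5 and allene 7, which is the dehydration product of ketodiester 6. Conjugate addition to the central allene carbon is metal-free, and the hindered phenol meets an unhindered sp carbon.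

**5 from 3 and 1.** The A1–O–B1 bond is cut to phenol 3 and bromide 2, the benzyl ether of 1; hydrogenolysis of 4 then frees the B4 hydroxyl. Compound 1 thus serves as ring B and as ring F.

## Roads not taken

**Alternative 1:** No ring bond is cut. The twelve hydroxyl-bearing carbons ortho to the hindered ether carbons of rings A to F are traced to acetyl groups, and the dodecaacetyl heptamer A2 is assembled by nucleophilic aromatic substitution at carbons activated by two ortho acetyls. A buffered strong peracid then turns all twelve acetyls of A2 into acetoxy groups by aryl migration, giving A1.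
- Merits: every ether bond is made by a dependable, metal-free substitution; the acetyl groups activate and mask at once; only known reaction types are used; twelve of the seventeen hydroxyls emerge as mildly cleavable acetates.
- Weak points: twelve oxidations on one molecule must all go to completion with aryl and not methyl migration, while the rings become more electron-rich and more open to ring hydroxylation. The ethers of A2 are themselves activated towards substitution, so a phenoxide used in a later coupling can exchange an earlier ether and scramble the sequence. Enolisable methyl ketones must survive repeated basic couplings. Five methyl ethers still need Lewis-acid cleavage, and the assembly is linear.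
- Comparison: in the certainty of its reaction types this road is ahead, since the ring synthesis of the chosen plan is untested. The chosen plan sets against it a convergent union of a dimer and a tetramer, a single uncertain event that can be probed early on easily made fragments, and an end-game of one ether cleavage.

**Alternative 2:** Ring G is cut at G1–G6, G3–G4 and G4–G5. The pentacarbonylchromium aryloxycarbene A4, which carries the hexamer on oxygen and an (E)-2-methoxyvinyl group on carbon, combines with the alkoxyacetylene A5 and one carbonyl ligand in a Dötz benzannulation to give A3.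
- Merits: the reaction type is known, runs under neutral conditions, and fixes the regiochemistry of ring G through the polarity of A5.
- Weak points: ring G is the simplest ring, and an equivalent unit can be bought (9). The hexamer must be finished first, so all five difficult ether bonds and six rings remain, and the sequence is fully linear. Aryloxycarbene complexes of zerovalent chromium are labile because aryloxide leaves easily from the carbene carbon. A4 would have to be made from a hindered hexameric phenol late in the route, with stoichiometric chromium. The free G4 hydroxyl and the ethyl ether of A3 bring no gain, since every ether is cleaved at the end.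
- Comparison: as a ring-forming reaction it is better precedented than the chosen key step. The chosen plan sets against it that its own ring synthesis replaces the most hindered late coupling and joins two fragments, whereas this one adds a ring that needs no synthesis.

**Alternative 3:** Ring D is cut at D2–D3, D1–D6 and D3–D4. Heating the racemic cyclobutenone A7 with the trimeric aryl ethynyl ether A8 gives a vinylketene, a cycloadduct, and after electrocyclic opening and closure the heptamer A6 with a free D3 hydroxyl (Danheiser benzannulation).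
- Merits: this road is more convergent than the chosen one, a trimer joining a trimer about the central ring. It builds the one unsymmetrical ring with both aryloxy groups in place, so the catechol differentiation that the chosen route solves with the formyl group of 15 does not arise. The reaction type is known for oxygenated alkynes, and the stereocentre of A7 disappears.
- Weak points: A7 needs three different oxygen substituents, with the aryloxy group on the carbon next to the carbonyl; simple exchange on squaric esters places nucleophiles on the other carbon. Its preparation with a trimeric aryloxy group would take several steps on a strained, heat- and acid-sensitive ring. A8 is an ynol ether of a di-ortho-substituted phenol, open to hydration and polymerisation, and such benzannulations usually need one partner in excess, here a precious trimer.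
- Comparison: in convergence and in precedent for the ring-forming reaction type this road is as good as or better than the chosen plan. The chosen plan sets against it two stable partners, each made from a phenol in one to three routine operations, arenes drawn entirely from catalogue methoxy compounds, and a ring C whose symmetry removes any regiochemical risk.

Key step: step 14

## Route

Step 1
Reactants: 1 4-bromo-2,6-dimethoxyphenol
Product: 2 2-(benzyloxy)-5-bromo-1,3-dimethoxybenzene
Conditions: BnBr, K2CO3, DMF, 60 °C
Reagents that add atoms: benzyl bromide, BrCc1ccccc1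
Why: Williamson etherification of the phenoxide; the benzyl group masks the B4 oxygen through the copper coupling and is removed later without touching methyl ethers.

Step 2
Reactants: 2 2-(benzyloxy)-5-bromo-1,3-dimethoxybenzene; 3 2,4,6-trimethoxyphenol
Product: 4 2-(benzyloxy)-1,3-dimethoxy-5-(2,4,6-trimethoxyphenoxy)benzene
Conditions: CuI (10 mol %), picolinic acid (20 mol %), K3PO4, DMSO, 100 °C, argon
Reagents that add atoms: none
Why: Ullmann diaryl ether synthesis with monovalent copper and picolinic acid, a combination known to join di-ortho-substituted phenols to electron-rich aryl bromides; the bromide carbon of 2 has two free ortho positions.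

Step 3
Reactants: 4 2-(benzyloxy)-1,3-dimethoxy-5-(2,4,6-trimethoxyphenoxy)benzene
Product: 5 2,6-dimethoxy-4-(2,4,6-trimethoxyphenoxy)phenol
Conditions: H2 (1 atm), Pd/C, EtOAc–MeOH, rt
Reagents that add atoms: none
Why: Hydrogenolysis of the benzyl aryl ether; methyl and diaryl ethers are inert and nothing else in 4 is reducible.

Step 4
Reactants: 6 dimethyl 3-oxopentanedioate
Product: 7 dimethyl penta-2,3-dienedioate (racemic allene)
Conditions: 2-chloro-1,3-dimethylimidazolinium chloride, Et3N, CH2Cl2, 0 °C to rt
Reagents that add atoms: none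
Why: Known dehydration of 3-oxoglutarates to allene-1,3-dicarboxylates: the enol oxygen is activated by the chloroimidazolinium salt and eliminated by the amine.

Step 5
Reactants: 5 2,6-dimethoxy-4-(2,4,6-trimethoxyphenoxy)phenol; 7 dimethyl penta-2,3-dienedioate
Product: 8 dimethyl (E)-3-(AB-aryloxy)pent-2-enedioate
Conditions: Et3N (0.2 equiv), THF, 0 °C to rt, slow addition of 7
Reagents that add atoms: none
Why: Base-catalysed conjugate (oxa-Michael) addition of the phenoxide to the central allene carbon, a known reaction of phenols with allenedioates; the E isomer with aryloxy trans to the ester is the more stable and expected product, and a Z component would give the same dienolate in step 14.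

Step 6
Reactants: 1 4-bromo-2,6-dimethoxyphenol; 9 5-iodo-1,2,3-trimethoxybenzene
Product: 10 5-bromo-1,3-dimethoxy-2-(3,4,5-trimethoxyphenoxy)benzene
Conditions: CuI (10 mol %), picolinic acid (20 mol %), K3PO4, DMSO, 80 °C, argon
Reagents that add atoms: none
Why: Chemoselective Ullmann etherification: monovalent copper reacts with the aryl iodide well below the temperature needed for an aryl bromide, and the C–Br bond of 1 sits on a phenoxide ring that is further deactivated.

Step 7
Reactants: 10 5-bromo-1,3-dimethoxy-2-(3,4,5-trimethoxyphenoxy)benzene; 11 4-hydroxy-3,5-dimethoxybenzaldehyde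
Product: 12 3,5-dimethoxy-4-[3,5-dimethoxy-4-(3,4,5-trimethoxyphenoxy)phenoxy]benzaldehyde
Conditions: CuI (20 mol %), picolinic acid (40 mol %), K3PO4, DMSO, 110 °C, argon
Reagents that add atoms: none
Why: Ullmann diaryl ether synthesis between a hindered phenol and an aryl bromide with free ortho positions; the aldehyde has no enolisable hydrogen and tolerates the phosphate base.

Step 8
Reactants: 12 3,5-dimethoxy-4-[3,5-dimethoxy-4-(3,4,5-trimethoxyphenoxy)phenoxy]benzaldehyde
Product: 14 3,5-dimethoxy-4-[3,5-dimethoxy-4-(3,4,5-trimethoxyphenoxy)phenoxy]phenol, via aryl formate 13 (not isolated)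
Conditions: mCPBA, CH2Cl2, 0 °C to rt; then K2CO3 (cat.), MeOH, rt
Reagents that add atoms: 3-chloroperbenzoic acid, OOC(=O)c1cccc(Cl)c1
Why: Baeyer–Villiger oxidation of an aryl aldehyde in which the aryl group with a para oxygen migrates in preference to hydrogen, as in the known conversion of 3,4,5-trimethoxybenzaldehyde into its phenol; the formate shields the new phenol from the peracid until methanolysis.

Step 9
Reactants: 14 3,5-dimethoxy-4-[3,5-dimethoxy-4-(3,4,5-trimethoxyphenoxy)phenoxy]phenol; 15 2-bromo-3,4,5-trimethoxybenzaldehyde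
Product: 16 3,4,5-trimethoxy-2-{3,5-dimethoxy-4-[3,5-dimethoxy-4-(3,4,5-trimethoxyphenoxy)phenoxy]phenoxy}benzaldehyde
Conditions: CuI (10 mol %), picolinic acid (20 mol %), K3PO4, DMSO, 90 °C, argon
Reagents that add atoms: none
Why: Ullmann etherification of an unhindered phenol with an aryl bromide activated by its ortho formyl group; the formyl group marks the future D1 oxygen, so the two adjacent oxygens of ring D are distinguished from the start.

Step 10
Reactants: 16 3,4,5-trimethoxy-2-{3,5-dimethoxy-4-[3,5-dimethoxy-4-(3,4,5-trimethoxyphenoxy)phenoxy]phenoxy}benzaldehyde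
Product: 18 3,4,5-trimethoxy-2-{3,5-dimethoxy-4-[3,5-dimethoxy-4-(3,4,5-trimethoxyphenoxy)phenoxy]phenoxy}phenol, via aryl formate 17 (not isolated)
Conditions: mCPBA, CH2Cl2, 0 °C to rt; then K2CO3 (cat.), MeOH, rt
Reagents that add atoms: 3-chloroperbenzoic acid, OOC(=O)c1cccc(Cl)c1
Why: Dakin-type Baeyer–Villiger oxidation; the formyl group has an ortho aryloxy and a para methoxy group, the pattern for which aryl migration is most reliable.

Step 11
Reactants: 18 3,4,5-trimethoxy-2-{3,5-dimethoxy-4-[3,5-dimethoxy-4-(3,4,5-trimethoxyphenoxy)phenoxy]phenoxy}phenol; 19 dimethyl 2-chloropropanedioate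
Product: 20 dimethyl 2-(DEFG-aryloxy)propanedioate
Conditions: K2CO3, acetone, reflux
Reagents that add atoms: none
Why: SN2 O-alkylation of the phenoxide by the chloromalonate, known for ortho-alkoxyphenols; the chloride is preferred to the bromide because it is less prone to transfer halogen to the electron-rich phenoxide.

Step 12
Reactants: 20 dimethyl 2-(DEFG-aryloxy)propanedioate
Product: 21 2-(DEFG-aryloxy)propanedioic acid
Conditions: LiOH, THF–MeOH–H2O, 0 °C to rt; then aq. HCl to pH 2 at 0 °C, evaporation below 25 °C
Reagents that add atoms: lithium hydroxide, [Li+].[OH-]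
Why: Saponification of both methyl esters; cold acidification and evaporation keep the aryloxymalonic acid from decarboxylating.

Step 13
Reactants: 21 2-(DEFG-aryloxy)propanedioic acid
Product: 22 2-(DEFG-aryloxy)propanedioyl dichloride
Conditions: (COCl)2, DMF (cat.), CH2Cl2, 0 °C to rt; evaporation, used at once
Reagents that add atoms: oxalyl chloride, O=C(Cl)C(Cl)=O
Why: Acid chloride formation through the chloroiminium intermediate under cold, neutral conditions; the by-products are gases, so crude 22 goes directly into step 14.

Step 14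
Reactants: 8 dimethyl (E)-3-(AB-aryloxy)pent-2-enedioate; 22 2-(DEFG-aryloxy)propanedioyl dichloride
Product: 25 dimethyl 4,6-dihydroxy-2-(AB-aryloxy)-5-(DEFG-aryloxy)benzene-1,3-dicarboxylate, via chlorocarbonyl ketene 23 (not isolated), via open-chain acyl chloride 24 (not isolated)
Conditions: MgCl2, Et3N, MeCN–CH2Cl2, 0 °C, 22 added over 6 h (5 mM final), then 45 °C; aq. HCl work-up
Reagents that add atoms: none
Why: Proposed new method: Et3N removes HCl from 22 to give ketene 23 and, with MgCl2, converts 8 into its magnesium dienolate, whose terminal carbon C2 attacks the ketene carbonyl to give the chelated enolate of 24 (first new bond, ring C2–C3). The remaining acid chloride of 24 is then attacked by the vinylogous carbon C4 in a 6-exo-trig C-acylation (second new bond, ring C5–C6), and two enolisations turn the cyclohexenedione into the aromatic 3,5-diol, which makes the closure irreversible. The closest known reaction types are the cyclocondensation of monosubstituted malonyl dichlorides and their chlorocarbonyl ketenes with 1,3-dinucleophiles, the magnesium-mediated C-acylation of malonate-type esters by acid chlorides, and the classical phloroglucinol synthesis from a malonate and a 3-oxoglutarate; a pair in which both partners carry aryloxy groups has not been described. No stereocentre is formed. The step needs C- over O-acylation and ring closure over chain growth: the aryl ether at C3 of 8 leaves no enol oxygen there, magnesium chelation ties up the ketone and ester oxygens of 24, the acid chloride is a far better electrophile than the methyl ester that would lead to a 2-pyranone, and high dilution with slow addition favours the intramolecular second acylation. Ring C is symmetrical about its C1–C4 axis, so no regiochemical question arises.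

Step 15
Reactants: 25 dimethyl 4,6-dihydroxy-2-(AB-aryloxy)-5-(DEFG-aryloxy)benzene-1,3-dicarboxylate
Product: 27 5-(AB-aryloxy)-2-(DEFG-aryloxy)benzene-1,3-diol, via heptamer diacid 26 (not isolated)
Conditions: KOH, H2O–DMSO, 100 °C, argon; then aq. HCl to pH 1–2, 60 °C
Reagents that add atoms: none
Why: Saponification of the two hindered salicylate-type esters, then protodecarboxylation of 26, whose carboxyl groups are each ortho and para to hydroxyl; this is the closing stage of the classical phloroglucinol synthesis.

Step 16
Reactants: 27 5-(AB-aryloxy)-2-(DEFG-aryloxy)benzene-1,3-diol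
Product: 28 5-[2,6-dihydroxy-4-(2,4,6-trihydroxyphenoxy)phenoxy]-2-{3,4,5-trihydroxy-2-[3,5-dihydroxy-4-[3,5-dihydroxy-4-(3,4,5-trihydroxyphenoxy)phenoxy]phenoxy]phenoxy}benzene-1,3-diol (CNP0304148.0)
Conditions: BBr3 (excess), CH2Cl2, −78 °C to rt, argon; then H2O, 0 °C; reverse-phase chromatography under argon
Reagents that add atoms: none
Why: Lewis-acid cleavage of all fifteen methyl aryl ethers by coordination of boron and bromide attack at methyl; diaryl ethers offer no alkyl carbon and survive, and hydrolysis of the aryl borates releases the heptadecaphenol.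

## Compound list

1 | 4-bromo-2,6-dimethoxyphenol | COc1cc(Br)cc(OC)c1O | starting material
2 | 2-(benzyloxy)-5-bromo-1,3-dimethoxybenzene | COc1cc(Br)cc(OC)c1OCc1ccccc1 | intermediate
3 | 2,4,6-trimethoxyphenol | COc1cc(OC)c(O)c(OC)c1 | starting material
4 | 2-(benzyloxy)-1,3-dimethoxy-5-(2,4,6-trimethoxyphenoxy)benzene | COc1cc(OC)c(Oc2cc(OC)c(OCc3ccccc3)c(OC)c2)c(OC)c1 | intermediate
5 | 2,6-dimethoxy-4-(2,4,6-trimethoxyphenoxy)phenol (AB phenol) | COc1cc(OC)c(Oc2cc(OC)c(O)c(OC)c2)c(OC)c1 | intermediate
6 | dimethyl 3-oxopentanedioate | COC(=O)CC(=O)CC(=O)OC | starting material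
7 | dimethyl penta-2,3-dienedioate (racemic allene) | COC(=O)C=C=CC(=O)OC | intermediate
8 | dimethyl (E)-3-[2,6-dimethoxy-4-(2,4,6-trimethoxyphenoxy)phenoxy]pent-2-enedioate | COC(=O)C/C(Oc1c(OC)cc(Oc2c(OC)cc(OC)cc2OC)cc1OC)=C\C(=O)OC | intermediate
9 | 5-iodo-1,2,3-trimethoxybenzene | COc1cc(I)cc(OC)c1OC | starting material
10 | 5-bromo-1,3-dimethoxy-2-(3,4,5-trimethoxyphenoxy)benzene | COc1cc(Br)cc(OC)c1Oc1cc(OC)c(OC)c(OC)c1 | intermediate
11 | 4-hydroxy-3,5-dimethoxybenzaldehyde (syringaldehyde) | COc1cc(C=O)cc(OC)c1O | starting material
12 | 3,5-dimethoxy-4-[3,5-dimethoxy-4-(3,4,5-trimethoxyphenoxy)phenoxy]benzaldehyde | COc1cc(C=O)cc(OC)c1Oc1cc(OC)c(Oc2cc(OC)c(OC)c(OC)c2)c(OC)c1 | intermediate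
13 | 3,5-dimethoxy-4-[3,5-dimethoxy-4-(3,4,5-trimethoxyphenoxy)phenoxy]phenyl formate | COc1cc(OC=O)cc(OC)c1Oc1cc(OC)c(Oc2cc(OC)c(OC)c(OC)c2)c(OC)c1 | intermediate (not isolated)
14 | 3,5-dimethoxy-4-[3,5-dimethoxy-4-(3,4,5-trimethoxyphenoxy)phenoxy]phenol (EFG phenol) | COc1cc(O)cc(OC)c1Oc1cc(OC)c(Oc2cc(OC)c(OC)c(OC)c2)c(OC)c1 | intermediate
15 | 2-bromo-3,4,5-trimethoxybenzaldehyde | COc1cc(C=O)c(Br)c(OC)c1OC | starting material
16 | 3,4,5-trimethoxy-2-{3,5-dimethoxy-4-[3,5-dimethoxy-4-(3,4,5-trimethoxyphenoxy)phenoxy]phenoxy}benzaldehyde | O=Cc1cc(OC)c(OC)c(OC)c1Oc1cc(OC)c(Oc2cc(OC)c(Oc3cc(OC)c(OC)c(OC)c3)c(OC)c2)c(OC)c1 | intermediate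
17 | 3,4,5-trimethoxy-2-{3,5-dimethoxy-4-[3,5-dimethoxy-4-(3,4,5-trimethoxyphenoxy)phenoxy]phenoxy}phenyl formate | O=COc1cc(OC)c(OC)c(OC)c1Oc1cc(OC)c(Oc2cc(OC)c(Oc3cc(OC)c(OC)c(OC)c3)c(OC)c2)c(OC)c1 | intermediate (not isolated)
18 | 3,4,5-trimethoxy-2-{3,5-dimethoxy-4-[3,5-dimethoxy-4-(3,4,5-trimethoxyphenoxy)phenoxy]phenoxy}phenol (DEFG phenol) | Oc1cc(OC)c(OC)c(OC)c1Oc1cc(OC)c(Oc2cc(OC)c(Oc3cc(OC)c(OC)c(OC)c3)c(OC)c2)c(OC)c1 | intermediate
19 | dimethyl 2-chloropropanedioate | COC(=O)C(Cl)C(=O)OC | starting material
20 | dimethyl 2-(DEFG-aryloxy)propanedioate | COC(=O)C(Oc1cc(OC)c(OC)c(OC)c1Oc1cc(OC)c(Oc2cc(OC)c(Oc3cc(OC)c(OC)c(OC)c3)c(OC)c2)c(OC)c1)C(=O)OC | intermediate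
21 | 2-(DEFG-aryloxy)propanedioic acid | OC(=O)C(Oc1cc(OC)c(OC)c(OC)c1Oc1cc(OC)c(Oc2cc(OC)c(Oc3cc(OC)c(OC)c(OC)c3)c(OC)c2)c(OC)c1)C(=O)O | intermediate
22 | 2-(DEFG-aryloxy)propanedioyl dichloride | O=C(Cl)C(Oc1cc(OC)c(OC)c(OC)c1Oc1cc(OC)c(Oc2cc(OC)c(Oc3cc(OC)c(OC)c(OC)c3)c(OC)c2)c(OC)c1)C(Cl)=O | intermediate
23 | 2-(DEFG-aryloxy)-3-oxoprop-2-enoyl chloride (chlorocarbonyl ketene) | O=C=C(Oc1cc(OC)c(OC)c(OC)c1Oc1cc(OC)c(Oc2cc(OC)c(Oc3cc(OC)c(OC)c(OC)c3)c(OC)c2)c(OC)c1)C(Cl)=O | intermediate (not isolated)
24 | dimethyl 3-(AB-aryloxy)-4-[3-chloro-2-(DEFG-aryloxy)-3-oxopropanoyl]pent-2-enedioate (mixture of stereoisomers and enol tautomers) | COC(=O)C=C(Oc1c(OC)cc(Oc2c(OC)cc(OC)cc2OC)cc1OC)C(C(=O)OC)C(=O)C(Oc1cc(OC)c(OC)c(OC)c1Oc1cc(OC)c(Oc2cc(OC)c(Oc3cc(OC)c(OC)c(OC)c3)c(OC)c2)c(OC)c1)C(Cl)=O | intermediate (not isolated)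
25 | dimethyl 4,6-dihydroxy-2-(AB-aryloxy)-5-(DEFG-aryloxy)benzene-1,3-dicarboxylate | COc1cc(OC)c(Oc2cc(OC)c(Oc3c(C(=O)OC)c(O)c(Oc4cc(OC)c(OC)c(OC)c4Oc4cc(OC)c(Oc5cc(OC)c(Oc6cc(OC)c(OC)c(OC)c6)c(OC)c5)c(OC)c4)c(O)c3C(=O)OC)c(OC)c2)c(OC)c1 | intermediate
26 | 4,6-dihydroxy-2-(AB-aryloxy)-5-(DEFG-aryloxy)benzene-1,3-dicarboxylic acid | COc1cc(OC)c(Oc2cc(OC)c(Oc3c(C(=O)O)c(O)c(Oc4cc(OC)c(OC)c(OC)c4Oc4cc(OC)c(Oc5cc(OC)c(Oc6cc(OC)c(OC)c(OC)c6)c(OC)c5)c(OC)c4)c(O)c3C(=O)O)c(OC)c2)c(OC)c1 | intermediate (not isolated)
27 | 5-(AB-aryloxy)-2-(DEFG-aryloxy)benzene-1,3-diol | COc1cc(OC)c(Oc2cc(OC)c(Oc3cc(O)c(Oc4cc(OC)c(OC)c(OC)c4Oc4cc(OC)c(Oc5cc(OC)c(Oc6cc(OC)c(OC)c(OC)c6)c(OC)c5)c(OC)c4)c(O)c3)c(OC)c2)c(OC)c1 | intermediate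
28 | 5-[2,6-dihydroxy-4-(2,4,6-trihydroxyphenoxy)phenoxy]-2-{3,4,5-trihydroxy-2-[3,5-dihydroxy-4-[3,5-dihydroxy-4-(3,4,5-trihydroxyphenoxy)phenoxy]phenoxy]phenoxy}benzene-1,3-diol | Oc1cc(O)c(Oc2cc(O)c(Oc3cc(O)c(Oc4cc(O)c(O)c(O)c4Oc4cc(O)c(Oc5cc(O)c(Oc6cc(O)c(O)c(O)c6)c(O)c5)c(O)c4)c(O)c3)c(O)c2)c(O)c1 | target

## Step count and risks

Total: 16 steps. Longest linear sequence: 11 steps (steps 6 to 16, from 1 and 9 to 28). The AB branch (steps 1 to 5) joins at step 14.

**Step 14 (key step, proposed new method).** Several processes can divert it: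
- incomplete enolisation of 8 under the soft conditions;
- O-acylation or lactonisation of the mono-acylated stage towards a 2-pyranone;
- chain growth by a second intermolecular acylation;
- dimerisation of the ketene;
- intramolecular Friedel–Crafts acylation of the very electron-rich position D2 by the acyl chloride.

The fallback uses known chemistry and makes the two bonds one after the other. It sets out from 20 and 8 and returns at 25. One ester of 20 is saponified with one equivalent of KOH in MeOH to the half ester, methyl hydrogen 2-(DEFG-aryloxy)propanedioate F1 (racemic). Oxalyl chloride converts it into methyl 3-chloro-2-(DEFG-aryloxy)-3-oxopropanoate F2. Compound 8 is C-acylated with F2 under MgCl2 and Et3N, the established magnesium-mediated acylation of active-methylene esters, to give the open-chain triester, dimethyl 3-(AB-aryloxy)-4-[3-methoxy-2-(DEFG-aryloxy)-3-oxopropanoyl]pent-2-enedioate F3. NaOMe in MeOH then closes ring C by Dieckmann condensation of C4 onto the malonate ester, with aromatisation, as in the classical phloroglucinol synthesis, and gives 25.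

**Step 13.** Decarboxylation of 21 during activation, premature loss of HCl to the ketene with dimerisation on concentration, and Friedel–Crafts ring closure at D2 are the likely losses. The fallback avoids an acid chloride. It sets out from 21 and returns at 25. Pentafluorophenyl trifluoroacetate and pyridine convert 21 into the storable double acyl donor, bis(pentafluorophenyl) 2-(DEFG-aryloxy)propanedioate F4. F4 is then condensed with the magnesium dienolate of 8 (MgCl2, Et3N, MeCN, rt to 45 °C) to give 25 with release of pentafluorophenol.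

**Step 16.** Fifteen cleavages must all go to completion while aryl borates precipitate, and the free polyphenol can oxidise during work-up and chromatography. The fallback changes the isolation from direct purification to derivatisation and release. It sets out from 27 and returns at 28. After the BBr3 treatment and quench, the crude product is acetylated in the same flask (Ac2O, pyridine) to the heptadecaacetate of 28 F5, which is stable to air and is purified on silica. The acetates are then removed with catalytic NaOMe in degassed MeOH (Zemplén transesterification), followed by neutralisation with an acidic resin, to give 28.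

**Step 6.** The chemoselectivity between C–I and C–Br may erode, so that 1 or product 10 enters the copper cycle and oligomeric ethers form; the phenoxide may also be oxidised. The fallback is a metal-free arylation in which the bromide cannot react. It sets out from 9 and 1 and returns at 10. Iodide 9 is oxidised with mCPBA and TsOH and captured by 1,3,5-trimethoxybenzene to give the trivalent iodine salt, (3,4,5-trimethoxyphenyl)(2,4,6-trimethoxyphenyl)iodonium 4-methylbenzenesulfonate F6. Phenol 1 and K2CO3 in toluene then receive the less electron-rich 3,4,5-trimethoxyphenyl group to give 10.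

**Step 7.** Coupling may be slow because the formyl-substituted, hindered phenoxide of 11 is a weak nucleophile and 10 is an electron-rich bromide; protodebromination of 10 would then compete. The fallback reverses the roles to an oxidative coupling. It sets out from 10 and returns at 12. Bromine–lithium exchange (n-BuLi, THF, −78 °C), triisopropyl borate and acidic work-up give [3,5-dimethoxy-4-(3,4,5-trimethoxyphenoxy)phenyl]boronic acid F7. F7 is joined to 11 by Chan–Lam coupling (Cu(OAc)2, pyridine, 4 Å molecular sieves, CH2Cl2, air, rt), a reaction of divalent copper that is known to accept di-ortho-substituted phenols, to give 12.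

## Further compounds

F1 | step 14 | methyl hydrogen 2-(DEFG-aryloxy)propanedioate (racemic) | COC(=O)C(Oc1cc(OC)c(OC)c(OC)c1Oc1cc(OC)c(Oc2cc(OC)c(Oc3cc(OC)c(OC)c(OC)c3)c(OC)c2)c(OC)c1)C(=O)O
F2 | step 14 | methyl 3-chloro-2-(DEFG-aryloxy)-3-oxopropanoate (racemic) | COC(=O)C(Oc1cc(OC)c(OC)c(OC)c1Oc1cc(OC)c(Oc2cc(OC)c(Oc3cc(OC)c(OC)c(OC)c3)c(OC)c2)c(OC)c1)C(Cl)=O
F3 | step 14 | dimethyl 3-(AB-aryloxy)-4-[3-methoxy-2-(DEFG-aryloxy)-3-oxopropanoyl]pent-2-enedioate (mixture of stereoisomers and enol tautomers) | COC(=O)C=C(Oc1c(OC)cc(Oc2c(OC)cc(OC)cc2OC)cc1OC)C(C(=O)OC)C(=O)C(Oc1cc(OC)c(OC)c(OC)c1Oc1cc(OC)c(Oc2cc(OC)c(Oc3cc(OC)c(OC)c(OC)c3)c(OC)c2)c(OC)c1)C(=O)OC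
F4 | step 13 | bis(pentafluorophenyl) 2-(DEFG-aryloxy)propanedioate | O=C(Oc1c(F)c(F)c(F)c(F)c1F)C(Oc1cc(OC)c(OC)c(OC)c1Oc1cc(OC)c(Oc2cc(OC)c(Oc3cc(OC)c(OC)c(OC)c3)c(OC)c2)c(OC)c1)C(=O)Oc1c(F)c(F)c(F)c(F)c1F
F5 | step 16 | heptadecaacetate of 28 (every hydroxyl as acetate) | CC(=O)Oc1cc(OC(C)=O)c(Oc2cc(OC(C)=O)c(Oc3cc(OC(C)=O)c(Oc4cc(OC(C)=O)c(OC(C)=O)c(OC(C)=O)c4Oc4cc(OC(C)=O)c(Oc5cc(OC(C)=O)c(Oc6cc(OC(C)=O)c(OC(C)=O)c(OC(C)=O)c6)c(OC(C)=O)c5)c(OC(C)=O)c4)c(OC(C)=O)c3)c(OC(C)=O)c2)c(OC(C)=O)c1
F6 | step 6 | (3,4,5-trimethoxyphenyl)(2,4,6-trimethoxyphenyl)iodonium 4-methylbenzenesulfonate | COc1cc([I+]c2c(OC)cc(OC)cc2OC)cc(OC)c1OC.Cc1ccc(S(=O)(=O)[O-])cc1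
F7 | step 7 | [3,5-dimethoxy-4-(3,4,5-trimethoxyphenoxy)phenyl]boronic acid | COc1cc(B(O)O)cc(OC)c1Oc1cc(OC)c(OC)c(OC)c1
A1 | alternative 1 | dodecaacetate penta-O-methyl ether of 28 (acetoxy at A2, A6, B3, B5, C3, C5, D3, D5, E3, E5, F3, F5; methoxy at A4, D4, G3, G4, G5) | COc1cc(OC(C)=O)c(Oc2cc(OC(C)=O)c(Oc3cc(OC(C)=O)c(Oc4cc(OC(C)=O)c(OC)c(OC(C)=O)c4Oc4cc(OC(C)=O)c(Oc5cc(OC(C)=O)c(Oc6cc(OC)c(OC)c(OC)c6)c(OC(C)=O)c5)c(OC(C)=O)c4)c(OC(C)=O)c3)c(OC(C)=O)c2)c(OC(C)=O)c1
A2 | alternative 1 | dodecaacetyl heptamer (an acetyl group in place of each acetoxy group of A1) | COc1cc(C(C)=O)c(Oc2cc(C(C)=O)c(Oc3cc(C(C)=O)c(Oc4cc(C(C)=O)c(OC)c(C(C)=O)c4Oc4cc(C(C)=O)c(Oc5cc(C(C)=O)c(Oc6cc(OC)c(OC)c(OC)c6)c(C(C)=O)c5)c(C(C)=O)c4)c(C(C)=O)c3)c(C(C)=O)c2)c(C(C)=O)c1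
A3 | alternative 2 | hexadeca-O-alkyl heptamer with ring G as 3-ethoxy-4-hydroxy-5-methoxyphenyl ether | COc1cc(OC)c(Oc2cc(OC)c(Oc3cc(OC)c(Oc4cc(OC)c(OC)c(OC)c4Oc4cc(OC)c(Oc5cc(OC)c(Oc6cc(OC)c(O)c(OCC)c6)c(OC)c5)c(OC)c4)c(OC)c3)c(OC)c2)c(OC)c1
A4 | alternative 2 | pentacarbonyl{[(ABCDEF-hexamer)oxy][(E)-2-methoxyethenyl]methylidene}chromium | COc1cc(OC)c(Oc2cc(OC)c(Oc3cc(OC)c(Oc4cc(OC)c(OC)c(OC)c4Oc4cc(OC)c(Oc5cc(OC)c(OC(/C=C/OC)=[Cr])c(OC)c5)c(OC)c4)c(OC)c3)c(OC)c2)c(OC)c1.[C-]#[O+].[C-]#[O+].[C-]#[O+].[C-]#[O+].[C-]#[O+]
A5 | alternative 2 | ethoxyacetylene | CCOC#C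
A6 | alternative 3 | hexadeca-O-methyl heptamer with free D3 hydroxyl | COc1cc(OC)c(Oc2cc(OC)c(Oc3cc(OC)c(Oc4cc(O)c(OC)c(OC)c4Oc4cc(OC)c(Oc5cc(OC)c(Oc6cc(OC)c(OC)c(OC)c6)c(OC)c5)c(OC)c4)c(OC)c3)c(OC)c2)c(OC)c1
A7 | alternative 3 | 2-{3,5-dimethoxy-4-[3,5-dimethoxy-4-(3,4,5-trimethoxyphenoxy)phenoxy]phenoxy}-3,4-dimethoxycyclobut-2-en-1-one (racemic at C4) | COC1C(OC)=C(Oc2cc(OC)c(Oc3cc(OC)c(Oc4cc(OC)c(OC)c(OC)c4)c(OC)c3)c(OC)c2)C1=O
A8 | alternative 3 | 2-(ethynyloxy)-1,3-dimethoxy-5-[2,6-dimethoxy-4-(2,4,6-trimethoxyphenoxy)phenoxy]benzene | C#COc1c(OC)cc(Oc2c(OC)cc(Oc3c(OC)cc(OC)cc3OC)cc2OC)cc1OC
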